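**Retrosynthetic overview**
1. The route rests on upper C4 being a diarylmethine between two phloroglucinol rings (upper ring A through C4a, lower ring A through C6), so a C4 cation can be carried by the future lower ring and trapped by upper ring A.
2. Last disconnections: global hydrogenolysis, then both galloyl esters (lower O3 and O3') in one acylation.
3. Lower ring C: O1–C2 by Mitsunobu etherification of the phenol para to the interflavan carbon with an erythro aryl epoxy alcohol, then C4–C4a by 6-endo epoxy-arene closure; the two ortho positions of that phenol are equivalent, so only the 4→6 isomer can form.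
4. Upper ring C (key): C4–C4a by cationic Friedel–Crafts closure of an acyclic carbinol, made from a 2,6-bis(benzyloxy)-4-silyloxyphenyllithium and an aldehyde whose C2/C3 centres come from an Evans syn glycolate aldol and a retentive Pd O-arylation.
5. Ring order: upper ring C (step 10), then lower ring C (step 19).

Key step: step 10

Remark: carbinol 17 is made and used as the mixture of its two C4 epimers, because step 10 passes through one cation; the 4',5'-diol of the lower ring B is masked as a diphenylmethylene ketal that falls in the final hydrogenolysis.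

**Route**

Step 1
Reactants: 1 (S)-4-benzyl-1,3-oxazolidin-2-one; 2 (benzyloxy)acetyl chloride
Product: 4 (S)-4-benzyl-3-[(benzyloxy)acetyl]-1,3-oxazolidin-2-one, via lithium oxazolidinide 3 (not isolated)
Conditions: n-BuLi, THF, −78 °C; then 2, −78 → 0 °C
Reagents that add atoms: none
Why: N-acylation of the lithiated oxazolidinone by the acid chloride is the standard loading of an Evans auxiliary and creates no stereocentre.

Step 2
Reactants: 4 (S)-4-benzyl-3-[(benzyloxy)acetyl]-1,3-oxazolidin-2-one; 5 4-(benzyloxy)benzaldehyde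
Product: 7 (S)-4-benzyl-3-[(2S,3R)-2-(benzyloxy)-3-[4-(benzyloxy)phenyl]-3-hydroxypropanoyl]-1,3-oxazolidin-2-one, via (Z)-boron enolate 6 (not isolated)
Conditions: Bu2BOTf, Et3N, CH2Cl2, −78 → 0 °C; then 5, −78 → 0 °C; pH 7 buffer, MeOH, 30% H2O2, 0 °C
Reagents that add atoms: none
Why: Evans syn aldol reaction, in which the (Z)-boron enolate 6 meets the aldehyde in a closed Zimmerman–Traxler chair on the enolate face away from the auxiliary benzyl group and so sets the 2S,3R (syn) pair that becomes upper C3 and C2.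

Step 3
Reactants: 7 the syn aldol adduct
Product: 8 (1R,2R)-2-(benzyloxy)-1-[4-(benzyloxy)phenyl]propane-1,3-diol
Conditions: LiBH4, MeOH (1 equiv), THF, 0 °C
Reagents that add atoms: none
Why: Hydride reduction of the exocyclic imide carbonyl cleaves the auxiliary reductively, frees the primary alcohol and leaves both stereocentres untouched.

Step 4
Reactants: 8 (1R,2R)-2-(benzyloxy)-1-[4-(benzyloxy)phenyl]propane-1,3-diol
Product: 9 (1R,2R)-2-(benzyloxy)-1-[4-(benzyloxy)phenyl]-3-[(tert-butyldiphenylsilyl)oxy]propan-1-ol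
Conditions: t-BuPh2SiCl, imidazole, CH2Cl2, 0 °C
Reagents that add atoms: tert-butyl(chloro)diphenylsilane, CC(C)(C)[Si](Cl)(c1ccccc1)c1ccccc1
Why: Silylation with a bulky chlorosilane is selective for the primary over the hindered secondary benzylic hydroxyl, and the diphenyl-tert-butylsilyl group should not migrate under the basic conditions of the next step.

Step 5
Reactants: 9 the mono-silylated diol; 10 1-bromo-3,5-bis(benzyloxy)benzene
Product: 11 tert-butyl{(2R,3R)-2-(benzyloxy)-3-[4-(benzyloxy)phenyl]-3-[3,5-bis(benzyloxy)phenoxy]propoxy}diphenylsilane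
Conditions: Pd2(dba)3 (2 mol %), RockPhos (6 mol %), Cs2CO3, toluene, 90 °C
Reagents that add atoms: none
Why: Palladium-catalysed C–O cross-coupling of a secondary alcohol with an aryl bromide (Buchwald–Hartwig etherification), in which the bulky biaryl phosphine should favour reductive elimination over β-hydride elimination; the carbinol C–O bond is not broken, so the future C2 keeps its R configuration.

Step 6
Reactants: 11 the silyl-protected aryl ether
Product: 12 (2R,3R)-2-(benzyloxy)-3-[4-(benzyloxy)phenyl]-3-[3,5-bis(benzyloxy)phenoxy]propan-1-ol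
Conditions: Bu4NF, THF, 0 °C → rt
Reagents that add atoms: none
Why: Fluoride-mediated cleavage of the silyl ether leaves the benzyl and aryl ethers intact.

Step 7
Reactants: 12 the primary alcohol
Product: 13 (2S,3R)-2-(benzyloxy)-3-[4-(benzyloxy)phenyl]-3-[3,5-bis(benzyloxy)phenoxy]propanal
Conditions: Dess–Martin periodinane, CH2Cl2, 0 °C → rt; used crude at once
Reagents that add atoms: none
Why: Dess–Martin oxidation works without base, so the α-benzyloxy aldehyde should form without epimerisation at the future C3 or β-elimination of the aryloxy group.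

Step 8
Reactants: 14 3,5-bis(benzyloxy)phenol
Product: 15 [3,5-bis(benzyloxy)phenoxy]tri(propan-2-yl)silane
Conditions: i-Pr3SiCl, imidazole, DMF, rt
Reagents that add atoms: chlorotri(propan-2-yl)silane, CC(C)[Si](Cl)(C(C)C)C(C)C
Why: Silylation of the phenol gives a bulky, base-stable silyl ether that marks the oxygen that later becomes O1 of the lower unit.

Step 9
Reactants: 15 [3,5-bis(benzyloxy)phenoxy]tri(propan-2-yl)silane; 13 the aldehyde
Product: 17 (2R,3R)-2-(benzyloxy)-3-[4-(benzyloxy)phenyl]-3-[3,5-bis(benzyloxy)phenoxy]-1-{2,6-bis(benzyloxy)-4-[tri(propan-2-yl)silyloxy]phenyl}propan-1-ol (both C1 epimers; C1 is the future upper C4), via aryllithium 16 (not isolated)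
Conditions: 15 (1.5 equiv), n-BuLi, THF, 0 °C; then 13, −78 °C
Reagents that add atoms: none
Why: Directed ortho-metalation at the carbon flanked by the two benzyloxy groups (the bulky silyloxy group is a poor director and shields its own neighbours) gives aryllithium 16, whose 1,2-addition to the aldehyde forms the C4–aryl bond; no control at C4 is needed because both epimers are used.

Step 10
Reactants: 17 the acyclic carbinol (both C4 epimers)
Product: 19 [3,5-bis(benzyloxy)-4-{(2R,3R,4S)-3,5,7-tris(benzyloxy)-2-[4-(benzyloxy)phenyl]chroman-4-yl}phenoxy]tri(propan-2-yl)silane (4β-aryl; 2,3-cis; 3,4-trans), via C4 benzylic cation 18 (not isolated)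
Conditions: BF3·OEt2, 4 Å MS, CH2Cl2 (high dilution), −78 → −40 °C
Reagents that add atoms: none
Why: BF3·OEt2 ionises the doubly ortho-oxygenated benzylic carbinol of either epimer to the single cation 18, delocalised into the 2,6-bis(benzyloxy)-4-silyloxyphenyl ring, and the 3,5-bis(benzyloxy)phenoxy group on C2 attacks it through one of its two equivalent ortho carbons and then rearomatises. The closest known reaction type is the acid-mediated intramolecular Friedel–Crafts alkylation of benzylic carbinols by tethered aryl ethers that gives 4-arylchromans. Upper ring C closes by C4–C4a bond formation in a 6-exo-trig mode, the cationic C4=aryl bond staying outside the new ring. The new C4 centre is controlled by the existing C2 and C3 centres through a half-chair transition state with the C2 aryl equatorial, the C3 benzyloxy axial and the lower ring pseudo-axial, which gives the 3,4-trans (4β) isomer, whereas the 3,4-cis alternative must either press the lower ring against the C5 benzyloxy group or set it syn-diaxial to the C2 aryl group. The step needs chemoselectivity between the two benzylic C–O bonds, which is secured because the trioxygenated benzyl cation forms far more readily than a 4-benzyloxybenzyl cation at C2.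

Step 11
Reactants: 19 the silyl-protected 4-arylflavan
Product: 20 3,5-bis(benzyloxy)-4-{(2R,3R,4S)-3,5,7-tris(benzyloxy)-2-[4-(benzyloxy)phenyl]chroman-4-yl}phenol
Conditions: Bu4NF, THF, 0 °C
Reagents that add atoms: none
Why: Fluoride cleaves the aryl silyl ether and frees the phenol para to the interflavan carbon, whose two ortho positions are equivalent.

Step 12
Reactants: 21 methyl 3,4,5-trihydroxybenzoate (methyl gallate)
Product: 22 methyl 7-hydroxy-2,2-diphenyl-1,3-benzodioxole-5-carboxylate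
Conditions: Ph2CCl2, neat, 170 °C
Reagents that add atoms: dichlorodiphenylmethane, ClC(Cl)(c1ccccc1)c1ccccc1
Why: Ketalisation of two adjacent phenols with the gem-dichloride gives the five-membered diphenylmethylene ketal and, since only one vicinal pair can be bridged, leaves one outer hydroxyl free.

Step 13
Reactants: 22 the hydroxy ketal ester
Product: 23 methyl 7-[(tert-butyldimethylsilyl)oxy]-2,2-diphenyl-1,3-benzodioxole-5-carboxylate
Conditions: t-BuMe2SiCl, imidazole, DMF, rt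
Reagents that add atoms: tert-butyl(chloro)dimethylsilane, CC(C)(C)[Si](C)(C)Cl
Why: Silylation of the remaining phenol marks the oxygen (future O3') that is later unmasked alone for galloylation.

Step 14
Reactants: 23 the silyl ketal ester
Product: 24 {7-[(tert-butyldimethylsilyl)oxy]-2,2-diphenyl-1,3-benzodioxol-5-yl}methanol
Conditions: i-Bu2AlH, CH2Cl2, −78 → 0 °C
Reagents that add atoms: none
Why: Hydride reduction of the ester gives the benzylic alcohol, and the aryl silyl ether and the ketal are stable to the reagent.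

Step 15
Reactants: 24 the benzylic alcohol
Product: 25 7-[(tert-butyldimethylsilyl)oxy]-2,2-diphenyl-1,3-benzodioxole-5-carbaldehyde
Conditions: MnO2, CH2Cl2, rt
Reagents that add atoms: none
Why: MnO2 oxidises benzylic alcohols selectively to aldehydes without over-oxidation.

Step 16
Reactants: 25 the aldehyde
Product: 26 rac-1-{7-[(tert-butyldimethylsilyl)oxy]-2,2-diphenyl-1,3-benzodioxol-5-yl}prop-2-en-1-ol
Conditions: vinylmagnesium bromide, THF, −78 → 0 °C
Reagents that add atoms: vinylmagnesium bromide, C=C[Mg]Br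
Why: Grignard 1,2-addition of the vinyl group gives the racemic allylic alcohol that is resolved in the next step.

Step 17
Reactants: 26 the racemic allylic alcohol
Product: 27 (S)-{7-[(tert-butyldimethylsilyl)oxy]-2,2-diphenyl-1,3-benzodioxol-5-yl}[(2R)-oxiran-2-yl]methanol (erythro)
Conditions: Ti(OiPr)4, L-(+)-diisopropyl tartrate, t-BuOOH (0.6 equiv), 4 Å MS, CH2Cl2, −20 °C
Reagents that add atoms: tert-butyl hydroperoxide, CC(C)(C)OO
Why: Sharpless kinetic resolution, in which the L-(+)-tartrate catalyst epoxidises the (R)-alcohol much faster and on one alkene face to give the erythro epoxy alcohol with an (S)-carbinol and an (R)-oxirane carbon, while the (S)-alcohol stays behind.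

Step 18
Reactants: 20 the phenol; 27 the erythro epoxy alcohol
Product: 28 (R)-{7-[(tert-butyldimethylsilyl)oxy]-2,2-diphenyl-1,3-benzodioxol-5-yl}[(2R)-oxiran-2-yl]methyl ether of phenol 20
Conditions: PPh3, DIAD, toluene, 0 °C → rt
Reagents that add atoms: none
Why: Mitsunobu etherification displaces the activated benzylic hydroxyl by the phenoxide in an SN2 step with inversion, which sets lower C2 as R, and the epoxide is inert under these neutral conditions.

Step 19
Reactants: 28 the aryl epoxy ether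
Product: 29 (2R,3R)-5,7-bis(benzyloxy)-2-{7-[(tert-butyldimethylsilyl)oxy]-2,2-diphenyl-1,3-benzodioxol-5-yl}-6-{(2R,3R)-3,5,7-tris(benzyloxy)-2-[4-(benzyloxy)phenyl]chroman-4β-yl}chroman-3-ol (both units 2,3-cis; upper unit 3,4-trans)
Conditions: AuCl3 (5 mol %), AgOTf (15 mol %), CH2Cl2, 0 °C → rt
Reagents that add atoms: none
Why: Gold-catalysed intramolecular Friedel–Crafts alkylation of the aryl ether by the epoxide (6-endo epoxy-arene cyclisation at the unsubstituted terminal carbon) forms lower C4–C4a without touching the C3–O bond, so C3 keeps the R configuration of the epoxide and the 2,3-cis flavan-3-ol results, and because both ortho positions of the aryl ether are equivalent the linkage is 4→6.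

Step 20
Reactants: 29 the silyl-protected dimer
Product: 30 (2R,3R)-5,7-bis(benzyloxy)-2-(7-hydroxy-2,2-diphenyl-1,3-benzodioxol-5-yl)-6-{(2R,3R)-3,5,7-tris(benzyloxy)-2-[4-(benzyloxy)phenyl]chroman-4β-yl}chroman-3-ol
Conditions: Bu4NF, THF, 0 °C
Reagents that add atoms: none
Why: Fluoride cleaves the aryl silyl ether and frees the C3' phenol next to the free C3 alcohol, while the ketal and all benzyl ethers stay.

Step 21
Reactants: 30 the phenol alcohol; 31 3,4,5-tris(benzyloxy)benzoyl chloride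
Product: 32 lower 3-O,3'-O-bis[3,4,5-tris(benzyloxy)benzoyl] ester of 30
Conditions: 31 (3 equiv), Et3N, DMAP, CH2Cl2, 0 °C → rt
Reagents that add atoms: none
Why: DMAP-catalysed acylation by the acid chloride esterifies the C3' phenol and the axial secondary C3 alcohol in one operation.

Step 22
Reactants: 32 the fully protected digallate
Product: 33 epiafzelechin-(4β→6)-epigallocatechin 3,3'-di-O-gallate (CNP0290965.1; upper unit 2R,3R,4S; lower unit 2R,3R)
Conditions: H2 (1 atm), Pd(OH)2/C, THF/MeOH, rt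
Reagents that add atoms: none
Why: Hydrogenolysis removes all twelve benzyl ethers and the diphenylmethylene ketal under neutral conditions that should leave the two esters, the stereocentres and the interflavan bond untouched.

**Compound list**
1 | (S)-4-benzyl-1,3-oxazolidin-2-one | O=C1OC[C@H](Cc2ccccc2)N1 | starting material
2 | (benzyloxy)acetyl chloride | O=C(Cl)COCc1ccccc1 | starting material
3 | lithium (S)-4-benzyl-2-oxo-1,3-oxazolidin-3-ide | [Li]N1[C@@H](Cc2ccccc2)COC1=O | intermediate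
4 | (S)-4-benzyl-3-[(benzyloxy)acetyl]-1,3-oxazolidin-2-one | O=C1OC[C@H](Cc2ccccc2)N1C(=O)COCc1ccccc1 | intermediate
5 | 4-(benzyloxy)benzaldehyde | O=Cc1ccc(OCc2ccccc2)cc1 | starting material
6 | (Z)-dibutylboron enolate of 4 | CCCCB(CCCC)O/C(=C\OCc1ccccc1)N1C(=O)OC[C@@H]1Cc1ccccc1 | intermediate
7 | (S)-4-benzyl-3-[(2S,3R)-2-(benzyloxy)-3-[4-(benzyloxy)phenyl]-3-hydroxypropanoyl]-1,3-oxazolidin-2-one | O=C1OC[C@H](Cc2ccccc2)N1C(=O)[C@@H](OCc1ccccc1)[C@@H](c1ccc(OCc2ccccc2)cc1)O | intermediate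
8 | (1R,2R)-2-(benzyloxy)-1-[4-(benzyloxy)phenyl]propane-1,3-diol | OC[C@@H](OCc1ccccc1)[C@@H](c1ccc(OCc2ccccc2)cc1)O | intermediate
9 | (1R,2R)-2-(benzyloxy)-1-[4-(benzyloxy)phenyl]-3-[(tert-butyldiphenylsilyl)oxy]propan-1-ol | CC(C)(C)[Si](c1ccccc1)(c1ccccc1)OC[C@@H](OCc1ccccc1)[C@@H](c1ccc(OCc2ccccc2)cc1)O | intermediate
10 | 1-bromo-3,5-bis(benzyloxy)benzene | Brc1cc(OCc2ccccc2)cc(OCc2ccccc2)c1 | starting material
11 | tert-butyl{(2R,3R)-2-(benzyloxy)-3-[4-(benzyloxy)phenyl]-3-[3,5-bis(benzyloxy)phenoxy]propoxy}diphenylsilane | CC(C)(C)[Si](c1ccccc1)(c1ccccc1)OC[C@@H](OCc1ccccc1)[C@@H](c1ccc(OCc2ccccc2)cc1)Oc1cc(OCc2ccccc2)cc(OCc2ccccc2)c1 | intermediate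
12 | (2R,3R)-2-(benzyloxy)-3-[4-(benzyloxy)phenyl]-3-[3,5-bis(benzyloxy)phenoxy]propan-1-ol | OC[C@@H](OCc1ccccc1)[C@@H](c1ccc(OCc2ccccc2)cc1)Oc1cc(OCc2ccccc2)cc(OCc2ccccc2)c1 | intermediate
13 | (2S,3R)-2-(benzyloxy)-3-[4-(benzyloxy)phenyl]-3-[3,5-bis(benzyloxy)phenoxy]propanal | O=C[C@@H](OCc1ccccc1)[C@@H](c1ccc(OCc2ccccc2)cc1)Oc1cc(OCc2ccccc2)cc(OCc2ccccc2)c1 | intermediate
14 | 3,5-bis(benzyloxy)phenol | Oc1cc(OCc2ccccc2)cc(OCc2ccccc2)c1 | starting material
15 | [3,5-bis(benzyloxy)phenoxy]tri(propan-2-yl)silane | CC(C)[Si](C(C)C)(C(C)C)Oc1cc(OCc2ccccc2)cc(OCc2ccccc2)c1 | intermediate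
16 | {2,6-bis(benzyloxy)-4-[tri(propan-2-yl)silyloxy]phenyl}lithium | [Li]c1c(OCc2ccccc2)cc(O[Si](C(C)C)(C(C)C)C(C)C)cc1OCc1ccccc1 | intermediate
17 | (2R,3R)-2-(benzyloxy)-3-[4-(benzyloxy)phenyl]-3-[3,5-bis(benzyloxy)phenoxy]-1-{2,6-bis(benzyloxy)-4-[tri(propan-2-yl)silyloxy]phenyl}propan-1-ol, both C1 epimers | CC(C)[Si](C(C)C)(C(C)C)Oc1cc(OCc2ccccc2)c(C(O)[C@@H](OCc2ccccc2)[C@@H](c2ccc(OCc3ccccc3)cc2)Oc2cc(OCc3ccccc3)cc(OCc3ccccc3)c2)c(OCc2ccccc2)c1 | intermediate
18 | C4 benzylic cation from 17 | CC(C)[Si](C(C)C)(C(C)C)Oc1cc(OCc2ccccc2)c([CH+][C@@H](OCc2ccccc2)[C@@H](c2ccc(OCc3ccccc3)cc2)Oc2cc(OCc3ccccc3)cc(OCc3ccccc3)c2)c(OCc2ccccc2)c1 | intermediate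
19 | [3,5-bis(benzyloxy)-4-{(2R,3R,4S)-3,5,7-tris(benzyloxy)-2-[4-(benzyloxy)phenyl]chroman-4-yl}phenoxy]tri(propan-2-yl)silane | CC(C)[Si](C(C)C)(C(C)C)Oc1cc(OCc2ccccc2)c(c(OCc2ccccc2)c1)[C@H]1c2c(OCc3ccccc3)cc(OCc3ccccc3)cc2O[C@H](c2ccc(OCc3ccccc3)cc2)[C@@H]1OCc1ccccc1 | intermediate
20 | 3,5-bis(benzyloxy)-4-{(2R,3R,4S)-3,5,7-tris(benzyloxy)-2-[4-(benzyloxy)phenyl]chroman-4-yl}phenol | Oc1cc(OCc2ccccc2)c(c(OCc2ccccc2)c1)[C@H]1c2c(OCc3ccccc3)cc(OCc3ccccc3)cc2O[C@H](c2ccc(OCc3ccccc3)cc2)[C@@H]1OCc1ccccc1 | intermediate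
21 | methyl 3,4,5-trihydroxybenzoate | COC(=O)c1cc(O)c(O)c(O)c1 | starting material
22 | methyl 7-hydroxy-2,2-diphenyl-1,3-benzodioxole-5-carboxylate | COC(=O)c1cc(O)c2c(c1)OC(c1ccccc1)(c1ccccc1)O2 | intermediate
23 | methyl 7-[(tert-butyldimethylsilyl)oxy]-2,2-diphenyl-1,3-benzodioxole-5-carboxylate | COC(=O)c1cc(O[Si](C)(C)C(C)(C)C)c2c(c1)OC(c1ccccc1)(c1ccccc1)O2 | intermediate
24 | {7-[(tert-butyldimethylsilyl)oxy]-2,2-diphenyl-1,3-benzodioxol-5-yl}methanol | OCc1cc(O[Si](C)(C)C(C)(C)C)c2c(c1)OC(c1ccccc1)(c1ccccc1)O2 | intermediate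
25 | 7-[(tert-butyldimethylsilyl)oxy]-2,2-diphenyl-1,3-benzodioxole-5-carbaldehyde | O=Cc1cc(O[Si](C)(C)C(C)(C)C)c2c(c1)OC(c1ccccc1)(c1ccccc1)O2 | intermediate
26 | rac-1-{7-[(tert-butyldimethylsilyl)oxy]-2,2-diphenyl-1,3-benzodioxol-5-yl}prop-2-en-1-ol | C=CC(O)c1cc(O[Si](C)(C)C(C)(C)C)c2c(c1)OC(c1ccccc1)(c1ccccc1)O2 | intermediate
27 | (S)-{7-[(tert-butyldimethylsilyl)oxy]-2,2-diphenyl-1,3-benzodioxol-5-yl}[(2R)-oxiran-2-yl]methanol | O[C@@H](c1cc(O[Si](C)(C)C(C)(C)C)c2c(c1)OC(c1ccccc1)(c1ccccc1)O2)[C@H]1CO1 | intermediate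
28 | (R)-{7-[(tert-butyldimethylsilyl)oxy]-2,2-diphenyl-1,3-benzodioxol-5-yl}[(2R)-oxiran-2-yl]methyl ether of phenol 20 | O(c1cc(OCc2ccccc2)c(c(OCc2ccccc2)c1)[C@H]1c2c(OCc3ccccc3)cc(OCc3ccccc3)cc2O[C@H](c2ccc(OCc3ccccc3)cc2)[C@@H]1OCc1ccccc1)[C@H](c1cc(O[Si](C)(C)C(C)(C)C)c2c(c1)OC(c1ccccc1)(c1ccccc1)O2)[C@H]1CO1 | intermediate
29 | (2R,3R)-5,7-bis(benzyloxy)-2-{7-[(tert-butyldimethylsilyl)oxy]-2,2-diphenyl-1,3-benzodioxol-5-yl}-6-{(2R,3R)-3,5,7-tris(benzyloxy)-2-[4-(benzyloxy)phenyl]chroman-4β-yl}chroman-3-ol | CC(C)(C)[Si](C)(C)Oc1cc(cc2OC(c3ccccc3)(c3ccccc3)Oc12)[C@H]1Oc2cc(OCc3ccccc3)c([C@H]3c4c(OCc5ccccc5)cc(OCc5ccccc5)cc4O[C@H](c4ccc(OCc5ccccc5)cc4)[C@@H]3OCc3ccccc3)c(OCc3ccccc3)c2C[C@H]1O | intermediate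
30 | (2R,3R)-5,7-bis(benzyloxy)-2-(7-hydroxy-2,2-diphenyl-1,3-benzodioxol-5-yl)-6-{(2R,3R)-3,5,7-tris(benzyloxy)-2-[4-(benzyloxy)phenyl]chroman-4β-yl}chroman-3-ol | Oc1cc(cc2OC(c3ccccc3)(c3ccccc3)Oc12)[C@H]1Oc2cc(OCc3ccccc3)c([C@H]3c4c(OCc5ccccc5)cc(OCc5ccccc5)cc4O[C@H](c4ccc(OCc5ccccc5)cc4)[C@@H]3OCc3ccccc3)c(OCc3ccccc3)c2C[C@H]1O | intermediate
31 | 3,4,5-tris(benzyloxy)benzoyl chloride | O=C(Cl)c1cc(OCc2ccccc2)c(OCc2ccccc2)c(OCc2ccccc2)c1 | starting material
32 | lower 3-O,3'-O-bis[3,4,5-tris(benzyloxy)benzoyl] ester of 30 | O=C(Oc1cc(cc2OC(c3ccccc3)(c3ccccc3)Oc12)[C@H]1Oc2cc(OCc3ccccc3)c([C@H]3c4c(OCc5ccccc5)cc(OCc5ccccc5)cc4O[C@H](c4ccc(OCc5ccccc5)cc4)[C@@H]3OCc3ccccc3)c(OCc3ccccc3)c2C[C@H]1OC(=O)c1cc(OCc2ccccc2)c(OCc2ccccc2)c(OCc2ccccc2)c1)c1cc(OCc2ccccc2)c(OCc2ccccc2)c(OCc2ccccc2)c1 | intermediate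
33 | epiafzelechin-(4β→6)-epigallocatechin 3,3'-di-O-gallate (CNP0290965.1) | O=C(Oc1cc([C@H]2Oc3cc(O)c([C@H]4c5c(O)cc(O)cc5O[C@H](c5ccc(O)cc5)[C@@H]4O)c(O)c3C[C@H]2OC(=O)c2cc(O)c(O)c(O)c2)cc(O)c1O)c1cc(O)c(O)c(O)c1 | target

**Step count**
Total: 22 steps. Longest linear sequence: 15 steps (steps 1–7, 9–11 and 18–22).

**Steps most likely to fail, with fallbacks**

Step 10 (key step). The cation may lose the C3 proton to give an enol ether, the closure may take a boat-like path and give the 3,4-cis isomer, or the closure may reverse under the acid and scramble C4. The fallback makes the same bond with the usual polarity; it sets out from aldehyde 13 and comes back at 19. Treating 13 with BF3·OEt2 and Et3SiH (CH2Cl2, −78 → 0 °C) should let the tethered 3,5-bis(benzyloxy)phenyl ether add to the activated aldehyde (intramolecular Friedel–Crafts hydroxyalkylation), and the C4 carbinol so formed is reduced ionically to tetra-O-benzyl-epiafzelechin F1. Oxidation of F1 at C4 with DDQ in the presence of 2-ethoxyethanol should give the 4β-(2-ethoxyethoxy) ether F2. Ionisation of F2 with TMSOTf (CH2Cl2, −78 °C) in the presence of an excess of silyl ether 15 gives a C4 cation held by upper ring A, which 15 should capture anti to the C3 benzyloxy group through its carbon para to the silyloxy group, giving 19.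

Step 5. β-Hydride elimination from the hindered benzylic palladium alkoxide, or base-induced silyl migration, may outrun C–O reductive elimination. The fallback forms the aryl ether by substitution with inversion; it sets out from 9 and comes back at 11. Dess–Martin oxidation of 9 gives the aryl ketone (2R)-2-(benzyloxy)-1-[4-(benzyloxy)phenyl]-3-[(tert-butyldiphenylsilyl)oxy]propan-1-one F3. Chelation-controlled reduction with Zn(BH4)2 (Et2O, −20 °C, Cram chelate through the α-benzyloxy group) should give the anti alcohol (1S,2R)-2-(benzyloxy)-1-[4-(benzyloxy)phenyl]-3-[(tert-butyldiphenylsilyl)oxy]propan-1-ol F4. Mitsunobu etherification of F4 with 3,5-bis(benzyloxy)phenol 14 (PPh3, DIAD, toluene, 0 °C) inverts the carbinol and gives 11.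

Step 19. The Lewis acid may ionise the lower C2–O bond (loss of configuration at C2), open the epoxide in the 5-exo sense, or cleave the acid-labile interflavan bond. The fallback closes the ring by an anionic alkylation; it sets out from phenol 20 and comes back at 30. Iodination of 20 ortho to the hydroxyl (I2, NaHCO3, THF/H2O, 0 °C; the two ortho positions are equivalent) gives 3,5-bis(benzyloxy)-2-iodo-4-{(2R,3R)-3,5,7-tris(benzyloxy)-2-[4-(benzyloxy)phenyl]chroman-4β-yl}phenol F5. Mitsunobu coupling of F5 with 27, as in step 18, gives the iodoaryl epoxy ether F6. Li2NiBr4 (THF, 0 °C) opens the epoxide at its terminal carbon to the bromohydrin F7, and Et3SiCl/imidazole gives its triethylsilyl ether F8. Ph3MgLi (THF, −78 → 0 °C) effects iodine–magnesium exchange, and the arylmagnesium displaces the primary bromide (6-exo-tet) to give the 3-O-triethylsilyl flavan F9. Bu4NF, as in step 20, removes both silyl groups from F9 and gives 30.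

**Further compounds**
F1 | step 10 | (2R,3R)-3,5,7-tris(benzyloxy)-2-[4-(benzyloxy)phenyl]chromane (tetra-O-benzyl-epiafzelechin) | C1c2c(OCc3ccccc3)cc(OCc3ccccc3)cc2O[C@H](c2ccc(OCc3ccccc3)cc2)[C@@H]1OCc1ccccc1
F2 | step 10 | (2R,3R,4S)-3,5,7-tris(benzyloxy)-2-[4-(benzyloxy)phenyl]-4-(2-ethoxyethoxy)chromane (4β ether) | CCOCCO[C@H]1c2c(OCc3ccccc3)cc(OCc3ccccc3)cc2O[C@H](c2ccc(OCc3ccccc3)cc2)[C@@H]1OCc1ccccc1
F3 | step 5 | (2R)-2-(benzyloxy)-1-[4-(benzyloxy)phenyl]-3-[(tert-butyldiphenylsilyl)oxy]propan-1-one | CC(C)(C)[Si](c1ccccc1)(c1ccccc1)OC[C@@H](OCc1ccccc1)C(=O)c1ccc(OCc2ccccc2)cc1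
F4 | step 5 | (1S,2R)-2-(benzyloxy)-1-[4-(benzyloxy)phenyl]-3-[(tert-butyldiphenylsilyl)oxy]propan-1-ol | CC(C)(C)[Si](c1ccccc1)(c1ccccc1)OC[C@@H](OCc1ccccc1)[C@H](c1ccc(OCc2ccccc2)cc1)O
F5 | step 19 | 3,5-bis(benzyloxy)-2-iodo-4-{(2R,3R)-3,5,7-tris(benzyloxy)-2-[4-(benzyloxy)phenyl]chroman-4β-yl}phenol | Oc1cc(OCc2ccccc2)c(c(OCc2ccccc2)c1I)[C@H]1c2c(OCc3ccccc3)cc(OCc3ccccc3)cc2O[C@H](c2ccc(OCc3ccccc3)cc2)[C@@H]1OCc1ccccc1
F6 | step 19 | (R)-{7-[(tert-butyldimethylsilyl)oxy]-2,2-diphenyl-1,3-benzodioxol-5-yl}[(2R)-oxiran-2-yl]methyl ether of iodophenol F5 | O(c1cc(OCc2ccccc2)c(c(OCc2ccccc2)c1I)[C@H]1c2c(OCc3ccccc3)cc(OCc3ccccc3)cc2O[C@H](c2ccc(OCc3ccccc3)cc2)[C@@H]1OCc1ccccc1)[C@H](c1cc(O[Si](C)(C)C(C)(C)C)c2c(c1)OC(c1ccccc1)(c1ccccc1)O2)[C@H]1CO1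
F7 | step 19 | bromohydrin from F6 (terminal bromide, secondary alcohol at the future lower C3) | O(c1cc(OCc2ccccc2)c(c(OCc2ccccc2)c1I)[C@H]1c2c(OCc3ccccc3)cc(OCc3ccccc3)cc2O[C@H](c2ccc(OCc3ccccc3)cc2)[C@@H]1OCc1ccccc1)[C@H](c1cc(O[Si](C)(C)C(C)(C)C)c2c(c1)OC(c1ccccc1)(c1ccccc1)O2)[C@H](O)CBr
F8 | step 19 | triethylsilyl ether of bromohydrin F7 | O(c1cc(OCc2ccccc2)c(c(OCc2ccccc2)c1I)[C@H]1c2c(OCc3ccccc3)cc(OCc3ccccc3)cc2O[C@H](c2ccc(OCc3ccccc3)cc2)[C@@H]1OCc1ccccc1)[C@H](c1cc(O[Si](C)(C)C(C)(C)C)c2c(c1)OC(c1ccccc1)(c1ccccc1)O2)[C@H](O[Si](CC)(CC)CC)CBr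
F9 | step 19 | 3-O-triethylsilyl ether of 29 | CC(C)(C)[Si](C)(C)Oc1cc(cc2OC(c3ccccc3)(c3ccccc3)Oc12)[C@H]1Oc2cc(OCc3ccccc3)c([C@H]3c4c(OCc5ccccc5)cc(OCc5ccccc5)cc4O[C@H](c4ccc(OCc5ccccc5)cc4)[C@@H]3OCc3ccccc3)c(OCc3ccccc3)c2C[C@H]1O[Si](CC)(CC)CC
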